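**Retrosynthetic overview**
- The target is the bis-phenol of an (E)-α-arylidene-β-benzyl-γ-butyrolactone; both phenols are unveiled last from silyl ethers.
- The exocyclic C=C comes from dehydration of a β-hydroxy lactone, so the key C–C bond (lactone C3 to the benzylic carbon) is made by an intermolecular aldol addition of a lactone enolate to a protected 3-hydroxy-4,5-dimethoxybenzaldehyde.
- The (R)-β-(guaiacylmethyl)-γ-butyrolactone comes from an Evans alkylation of an N-(dihydroferuloyl)oxazolidinone with tert-butyl bromoacetate, reductive auxiliary removal and acid lactonisation; this sets the only stereocentre.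
- Ring order: both arenes are bought; the γ-lactone is the only ring formed (before the aldol), and the arylidene is installed after it.

Assumption: all carbon-bearing starting materials, including the hydroxy-dimethoxy aldehyde, are taken as inexpensive catalogue chemicals; the target is read as (3E,4R); TBS = tert-butyldimethylsilyl.

**Route**

Step 1
Reactants: 1 ferulic acid [(2E)-3-(4-hydroxy-3-methoxyphenyl)prop-2-enoic acid]
Product: 2 dihydroferulic acid [3-(4-hydroxy-3-methoxyphenyl)propanoic acid]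
Conditions: H2 (1 atm), 10% Pd/C, MeOH, rt
Reagents that add atoms: none
Why: Heterogeneous catalytic hydrogenation saturates the cinnamic C=C without touching the arene, the acid or the phenol.

Step 2
Reactants: 2 dihydroferulic acid
Product: 4 3-[4-(TBSO)-3-methoxyphenyl]propanoic acid, via bis-silylated ester-ether 3 (not isolated)
Conditions: TBSCl (2.5 equiv), imidazole (5 equiv), DMF, rt; then AcOH/THF/H2O (3:1:1), rt
Reagents that add atoms: TBSCl (tert-butyldimethylsilyl chloride), CC(C)(C)[Si](C)(C)Cl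
Why: Imidazole-promoted silylation caps both OH groups, and the much more labile silyl ester is then hydrolysed selectively by mild aqueous acid while the aryl silyl ether stays.

Step 3
Reactants: 4 3-[4-(TBSO)-3-methoxyphenyl]propanoic acid; 5 (4S)-4-benzyl-1,3-oxazolidin-2-one
Product: 7 (4S)-4-benzyl-3-{3-[4-(TBSO)-3-methoxyphenyl]propanoyl}-1,3-oxazolidin-2-one, via mixed pivalic anhydride 6 (not isolated)
Conditions: PivCl (1.1 equiv), Et3N (2.5 equiv), THF, −20 °C; then LiCl (1.1 equiv), 5 (1.0 equiv), −20 °C → rt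
Reagents that add atoms: none
Why: N-acylation of the Evans auxiliary through a mixed anhydride, in which the LiCl/Et3N-activated oxazolidinone attacks the unhindered acyl carbonyl; no stereocentre is touched.

Step 4
Reactants: 7 (4S)-4-benzyl-3-{3-[4-(TBSO)-3-methoxyphenyl]propanoyl}-1,3-oxazolidin-2-one; 8 tert-butyl bromoacetate
Product: 10 tert-butyl (3R)-4-[(4S)-4-benzyl-2-oxo-1,3-oxazolidin-3-yl]-3-{[4-(TBSO)-3-methoxyphenyl]methyl}-4-oxobutanoate, via sodium Z-enolate 9 (not isolated)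
Conditions: NaN(SiMe3)2 (1.1 equiv), THF, −78 °C; then 8 (2.5 equiv), −78 → −45 °C
Reagents that add atoms: none
Why: Evans asymmetric alkylation, in which the chelated Z-enolate is alkylated on the face opposite the auxiliary's benzyl group, giving the (3R) centre (dr typically ≥ 95:5, minor isomer removed by chromatography).

Step 5
Reactants: 10 tert-butyl (3R)-4-[(4S)-4-benzyl-2-oxo-1,3-oxazolidin-3-yl]-3-{[4-(TBSO)-3-methoxyphenyl]methyl}-4-oxobutanoate
Product: 11 tert-butyl (3R)-4-[4-(TBSO)-3-methoxyphenyl]-3-(hydroxymethyl)butanoate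
Conditions: LiBH4 (1.5 equiv), H2O (1.5 equiv), Et2O, 0 °C
Reagents that add atoms: none
Why: Chemoselective reductive cleavage of the imide (its exocyclic carbonyl is far more electrophilic than the hindered tert-butyl ester) gives the primary alcohol and returns the auxiliary without enolising the stereocentre.

Step 6
Reactants: 11 tert-butyl (3R)-4-[4-(TBSO)-3-methoxyphenyl]-3-(hydroxymethyl)butanoate
Product: 12 (4R)-4-{[4-(TBSO)-3-methoxyphenyl]methyl}oxolan-2-one
Conditions: CF3CO2H/CH2Cl2 (1:5), 0 °C → rt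
Reagents that add atoms: none
Why: Acid-mediated tert-butyl ester cleavage (loss of isobutene) followed by 5-exo lactonisation; the stereocentre is not at a reacting carbon and the aryl silyl ether tolerates anhydrous CF3CO2H.

Step 7
Reactants: 13 3-hydroxy-4,5-dimethoxybenzaldehyde
Product: 14 3-(TBSO)-4,5-dimethoxybenzaldehyde
Conditions: TBSCl (1.2 equiv), imidazole (2.5 equiv), DMF, rt
Reagents that add atoms: TBSCl (tert-butyldimethylsilyl chloride), CC(C)(C)[Si](C)(C)Cl
Why: Standard phenol silylation removes the acidic OH that would quench the enolate in the next step.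

Step 8
Reactants: 12 (4R)-4-{[4-(TBSO)-3-methoxyphenyl]methyl}oxolan-2-one; 14 3-(TBSO)-4,5-dimethoxybenzaldehyde
Product: 17 (3S,4R)-3-{[3-(TBSO)-4,5-dimethoxyphenyl](hydroxy)methyl}-4-{[4-(TBSO)-3-methoxyphenyl]methyl}oxolan-2-one (both carbinol epimers), via lithium enolate 15 (not isolated), via lithium aldolate 16 (not isolated)
Conditions: LiN(SiMe3)2 (1.1 equiv), THF, −78 °C, 45 min; then 14 (1.2 equiv), −78 °C; AcOH quench at −78 °C
Reagents that add atoms: none
Why: Directed intermolecular aldol addition of the kinetic lactone enolate to a non-enolisable aldehyde, anti to the C4 substituent (3,4-trans); C4 is not enolisable and the two new centres are erased in the next step, so their ratio does not matter.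

Step 9
Reactants: 17 (3S,4R)-3-{[3-(TBSO)-4,5-dimethoxyphenyl](hydroxy)methyl}-4-{[4-(TBSO)-3-methoxyphenyl]methyl}oxolan-2-one
Product: 19 (3E,4R)-3-{[3-(TBSO)-4,5-dimethoxyphenyl]methylidene}-4-{[4-(TBSO)-3-methoxyphenyl]methyl}oxolan-2-one, via acetate 18 (not isolated)
Conditions: Ac2O (2 equiv), Et3N (3 equiv), DMAP (0.1 equiv), CH2Cl2, 0 °C → rt; then DBU (3 equiv), rt → 40 °C
Reagents that add atoms: none
Why: O-acetylation followed by E1cB elimination completes the aldol condensation and gives the more stable E-alkene (aryl anti to the lactone carbonyl); base-only conditions avoid the acid-triggered Friedel–Crafts closure to an aryltetralin.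

Step 10
Reactants: 19 (3E,4R)-3-{[3-(TBSO)-4,5-dimethoxyphenyl]methylidene}-4-{[4-(TBSO)-3-methoxyphenyl]methyl}oxolan-2-one
Product: 20 (3E,4R)-3-[(3-hydroxy-4,5-dimethoxyphenyl)methylidene]-4-[(4-hydroxy-3-methoxyphenyl)methyl]oxolan-2-one
Conditions: Bu4NF (2.4 equiv), AcOH (2.6 equiv), THF, 0 °C
Reagents that add atoms: none
Why: Fluoride-mediated desilylation of both aryl silyl ethers, buffered with AcOH so that no free phenoxide or basic fluoride can add to or isomerise the arylidene lactone.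

**Compound list**

1 | ferulic acid, (2E)-3-(4-hydroxy-3-methoxyphenyl)prop-2-enoic acid | COc1cc(/C=C/C(=O)O)ccc1O | starting material
2 | dihydroferulic acid, 3-(4-hydroxy-3-methoxyphenyl)propanoic acid | COc1cc(CCC(=O)O)ccc1O | intermediate
3 | tert-butyldimethylsilyl 3-[4-(tert-butyldimethylsilyloxy)-3-methoxyphenyl]propanoate | COc1cc(CCC(=O)O[Si](C)(C)C(C)(C)C)ccc1O[Si](C)(C)C(C)(C)C | intermediate
4 | 3-[4-(tert-butyldimethylsilyloxy)-3-methoxyphenyl]propanoic acid | COc1cc(CCC(=O)O)ccc1O[Si](C)(C)C(C)(C)C | intermediate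
5 | (4S)-4-benzyl-1,3-oxazolidin-2-one | O=C1N[C@@H](Cc2ccccc2)CO1 | starting material
6 | 3-[4-(tert-butyldimethylsilyloxy)-3-methoxyphenyl]propanoic pivalic anhydride | COc1cc(CCC(=O)OC(=O)C(C)(C)C)ccc1O[Si](C)(C)C(C)(C)C | intermediate
7 | (4S)-4-benzyl-3-{3-[4-(tert-butyldimethylsilyloxy)-3-methoxyphenyl]propanoyl}-1,3-oxazolidin-2-one | COc1cc(CCC(=O)N2[C@@H](Cc3ccccc3)COC2=O)ccc1O[Si](C)(C)C(C)(C)C | intermediate
8 | tert-butyl bromoacetate | CC(C)(C)OC(=O)CBr | starting material
9 | sodium (1Z)-1-[(4S)-4-benzyl-2-oxo-1,3-oxazolidin-3-yl]-3-[4-(tert-butyldimethylsilyloxy)-3-methoxyphenyl]prop-1-en-1-olate | COc1cc(C/C=C(\[O-])N2[C@@H](Cc3ccccc3)COC2=O)ccc1O[Si](C)(C)C(C)(C)C.[Na+] | intermediate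
10 | tert-butyl (3R)-4-[(4S)-4-benzyl-2-oxo-1,3-oxazolidin-3-yl]-3-{[4-(tert-butyldimethylsilyloxy)-3-methoxyphenyl]methyl}-4-oxobutanoate | CC(C)(C)OC(=O)C[C@@H](Cc1ccc(O[Si](C)(C)C(C)(C)C)c(OC)c1)C(=O)N1[C@@H](Cc2ccccc2)COC1=O | intermediate
11 | tert-butyl (3R)-4-[4-(tert-butyldimethylsilyloxy)-3-methoxyphenyl]-3-(hydroxymethyl)butanoate | CC(C)(C)OC(=O)C[C@@H](Cc1ccc(O[Si](C)(C)C(C)(C)C)c(OC)c1)CO | intermediate
12 | (4R)-4-{[4-(tert-butyldimethylsilyloxy)-3-methoxyphenyl]methyl}oxolan-2-one | O=C1C[C@@H](Cc2ccc(O[Si](C)(C)C(C)(C)C)c(OC)c2)CO1 | intermediate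
13 | 3-hydroxy-4,5-dimethoxybenzaldehyde | O=Cc1cc(O)c(OC)c(OC)c1 | starting material
14 | 3-(tert-butyldimethylsilyloxy)-4,5-dimethoxybenzaldehyde | O=Cc1cc(O[Si](C)(C)C(C)(C)C)c(OC)c(OC)c1 | intermediate
15 | lithium (4R)-4-{[4-(tert-butyldimethylsilyloxy)-3-methoxyphenyl]methyl}-4,5-dihydrofuran-2-olate | [Li+].[O-]C1=C[C@@H](Cc2ccc(O[Si](C)(C)C(C)(C)C)c(OC)c2)CO1 | intermediate
16 | lithium alkoxide of 17 (3,4-trans, both carbinol epimers) | O=C1OC[C@H](Cc2ccc(O[Si](C)(C)C(C)(C)C)c(OC)c2)[C@H]1C([O-])c1cc(O[Si](C)(C)C(C)(C)C)c(OC)c(OC)c1.[Li+] | intermediate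
17 | (3S,4R)-3-{[3-(tert-butyldimethylsilyloxy)-4,5-dimethoxyphenyl](hydroxy)methyl}-4-{[4-(tert-butyldimethylsilyloxy)-3-methoxyphenyl]methyl}oxolan-2-one (both carbinol epimers) | O=C1OC[C@H](Cc2ccc(O[Si](C)(C)C(C)(C)C)c(OC)c2)[C@H]1C(O)c1cc(O[Si](C)(C)C(C)(C)C)c(OC)c(OC)c1 | intermediate
18 | [3-(tert-butyldimethylsilyloxy)-4,5-dimethoxyphenyl][(3S,4R)-4-{[4-(tert-butyldimethylsilyloxy)-3-methoxyphenyl]methyl}-2-oxooxolan-3-yl]methyl acetate (both epimers) | O=C1OC[C@H](Cc2ccc(O[Si](C)(C)C(C)(C)C)c(OC)c2)[C@H]1C(OC(C)=O)c1cc(O[Si](C)(C)C(C)(C)C)c(OC)c(OC)c1 | intermediate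
19 | (3E,4R)-3-{[3-(tert-butyldimethylsilyloxy)-4,5-dimethoxyphenyl]methylidene}-4-{[4-(tert-butyldimethylsilyloxy)-3-methoxyphenyl]methyl}oxolan-2-one | COc1cc(C[C@H]2COC(=O)/C2=C/c2cc(O[Si](C)(C)C(C)(C)C)c(OC)c(OC)c2)ccc1O[Si](C)(C)C(C)(C)C | intermediate
20 | (3E,4R)-3-[(3-hydroxy-4,5-dimethoxyphenyl)methylidene]-4-[(4-hydroxy-3-methoxyphenyl)methyl]oxolan-2-one | COc1cc(C[C@H]2COC(=O)/C2=C/c2cc(O)c(OC)c(OC)c2)ccc1O | target

**Step count and risks**

Total steps: 10. Longest linear sequence: 9 (steps 1–6, then 8, 9 and 10); step 7 is a one-step side branch.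

The three steps most likely to fail:

Step 4 (Evans alkylation with tert-butyl bromoacetate; risk of incomplete conversion or eroded dr). The fallback sets out from 7 and changes how the two lactone carbons are brought in. Alkylation of 7 with the more reactive allyl iodide (NaN(SiMe3)2, THF, −78 °C, same facial control) gives (4S)-4-benzyl-3-[(2S)-2-{[4-(tert-butyldimethylsilyloxy)-3-methoxyphenyl]methyl}pent-4-enoyl]-1,3-oxazolidin-2-one F1. LiBH4/H2O in Et2O then releases (2S)-2-{[4-(tert-butyldimethylsilyloxy)-3-methoxyphenyl]methyl}pent-4-en-1-ol F2. Oxidative cleavage of the alkene (OsO4 cat., NaIO4, 2,6-lutidine, dioxane/H2O) gives a hydroxy aldehyde that closes to the lactol (4R)-4-{[4-(tert-butyldimethylsilyloxy)-3-methoxyphenyl]methyl}oxolan-2-ol F3. Oxidation with TEMPO (cat.)/PhI(OAc)2 in CH2Cl2 returns to the route at lactone 12.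

Step 8 (aldol of the lithium enolate; risk of retro-aldol, low conversion with the electron-rich aldehyde, or silyl transfer to the aldolate). The fallback sets out from 12 and replaces the basic enolate by a neutral nucleophile. Trapping with LiN(SiMe3)2/Me3SiCl in THF at −78 °C gives the silyl ketene acetal (4R)-4-{[4-(tert-butyldimethylsilyloxy)-3-methoxyphenyl]methyl}-2-(trimethylsilyloxy)-4,5-dihydrofuran F4. This undergoes a Mukaiyama aldol addition to 14 with BF3·OEt2 in CH2Cl2 at −78 °C, and mild aqueous citric acid work-up removes the O-SiMe3 group, coming back to the route at 17.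

Step 9 (acetylation/E1cB; risk of sluggish elimination or an E/Z mixture). The fallback sets out from 17 and separates dehydration from geometry control. A base-free concerted syn-dehydration with the Burgess reagent (toluene, 50 °C) will, from the carbinol epimer mixture, give 19 together with its geometric isomer (3Z,4R)-3-{[3-(tert-butyldimethylsilyloxy)-4,5-dimethoxyphenyl]methylidene}-4-{[4-(tert-butyldimethylsilyloxy)-3-methoxyphenyl]methyl}oxolan-2-one F5. The unseparated mixture is then equilibrated with I2 (5 mol%) in CH2Cl2 under visible light, which funnels F5 into the more stable E-isomer and rejoins the route at 19.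

**Further compounds**

F1 | step 4 | (4S)-4-benzyl-3-[(2S)-2-{[4-(tert-butyldimethylsilyloxy)-3-methoxyphenyl]methyl}pent-4-enoyl]-1,3-oxazolidin-2-one | C=CC[C@@H](Cc1ccc(O[Si](C)(C)C(C)(C)C)c(OC)c1)C(=O)N1[C@@H](Cc2ccccc2)COC1=O
F2 | step 4 | (2S)-2-{[4-(tert-butyldimethylsilyloxy)-3-methoxyphenyl]methyl}pent-4-en-1-ol | C=CC[C@@H](Cc1ccc(O[Si](C)(C)C(C)(C)C)c(OC)c1)CO
F3 | step 4 | (4R)-4-{[4-(tert-butyldimethylsilyloxy)-3-methoxyphenyl]methyl}oxolan-2-ol (anomer mixture) | OC1C[C@@H](Cc2ccc(O[Si](C)(C)C(C)(C)C)c(OC)c2)CO1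
F4 | step 8 | (4R)-4-{[4-(tert-butyldimethylsilyloxy)-3-methoxyphenyl]methyl}-2-(trimethylsilyloxy)-4,5-dihydrofuran | C[Si](C)(C)OC1=C[C@@H](Cc2ccc(O[Si](C)(C)C(C)(C)C)c(OC)c2)CO1
F5 | step 9 | (3Z,4R)-3-{[3-(tert-butyldimethylsilyloxy)-4,5-dimethoxyphenyl]methylidene}-4-{[4-(tert-butyldimethylsilyloxy)-3-methoxyphenyl]methyl}oxolan-2-one | COc1cc(C[C@H]2COC(=O)/C2=C\c2cc(O[Si](C)(C)C(C)(C)C)c(OC)c(OC)c2)ccc1O[Si](C)(C)C(C)(C)C
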